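**Assumption:** Pestalone H has no stereocentre and is achiral, so "single enantiomer" is taken to mean the constitution given; no stereocontrol is needed.

## Retrosynthetic overview

1. Pestalone H ⇒ aryl–prenyl bond (last step, Stille coupling of a ring B aryl iodide), after ring B has been formylated and iodinated para to its two ether oxygens.
2. The diaryl ketone ⇒ an aryl ester, by a 1,3-shift of the aroyl group from the ring A oxygen to the neighbouring ring A carbon (new deprotonative ester Fries).
3. The aryl ester ⇒ the C–O bond between the ring A phenol oxygen and the ring B carboxyl carbon; this bond unites the two halves.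
4. The ring A phenol ⇒ 3-methoxy-5-methylphenol by ortho-chlorination, then para-bromination; the only hydrogen left on ring A marks the acylation site.
5. No ring is built: ring A and ring B are both bought as benzene derivatives.

## Route

Step 1
Reactants: 1 3-methoxy-5-methylphenol
Product: 2 2-chloro-5-methoxy-3-methylphenol
Conditions: SO2Cl2 (1.05 equiv), 2,2,6,6-tetramethylpiperidine (5 mol%), toluene, 0 °C to rt
Reagents that add atoms: sulfuryl chloride, O=S(=O)(Cl)Cl
Why: Amine-catalysed ortho-selective electrophilic chlorination of a phenol: the N-chloroamine, hydrogen-bonded to the OH in a non-polar solvent, delivers chlorine to the ortho carbon that is also para to OMe, while the other ortho carbon between the two oxygens is the least reactive site of this ring.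

Step 2
Reactants: 2 2-chloro-5-methoxy-3-methylphenol
Product: 3 4-bromo-2-chloro-5-methoxy-3-methylphenol
Conditions: NBS (1.0 equiv), MeCN, −20 °C to 0 °C
Reagents that add atoms: N-bromosuccinimide, O=C1CCC(=O)N1Br
Why: Electrophilic aromatic bromination in a polar solvent goes para to the free OH; the only other free carbon lies between the two oxygens and reacts last, so one equivalent stops at the monobromide.

Step 3
Reactants: 3 4-bromo-2-chloro-5-methoxy-3-methylphenol; 4 3,5-bis(benzyloxy)benzoic acid
Product: 5 4-bromo-2-chloro-5-methoxy-3-methylphenyl 3,5-bis(benzyloxy)benzoate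
Conditions: DCC (1.1 equiv), DMAP (10 mol%), CH2Cl2, 0 °C to rt
Reagents that add atoms: none
Why: Steglich esterification of an acidic, mono-ortho-substituted phenol is reliable and forms the C–O bond that joins ring A to ring B, placing the aroyl group next to the single ring A hydrogen.

Step 4
Reactants: 5 4-bromo-2-chloro-5-methoxy-3-methylphenyl 3,5-bis(benzyloxy)benzoate
Product: 7 [3,5-bis(benzyloxy)phenyl](3-bromo-5-chloro-6-hydroxy-2-methoxy-4-methylphenyl)methanone, via ortho-lithiated ester 6 (not isolated)
Conditions: LiTMP (1.5 equiv; from 2,2,6,6-tetramethylpiperidine and n-BuLi, THF, 0 °C), then slow addition of 5, THF, −78 °C to −20 °C; then 1 M HCl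
Reagents that add atoms: none
Why: Proposed new method: a deprotonative anionic ortho-Fries (1,3 O-to-C aroyl shift) of a plain aryl aroate on a pentasubstituted bromo-chloro ring; LiTMP removes the only ring A hydrogen (between OMe and the acyloxy oxygen, further acidified by the meta Cl and Br), aryllithium 6 adds to its own ester carbonyl through a four-membered transition state, and the tetrahedral intermediate opens to the chelated lithium phenoxide of 7; this irreversible shift drains any reversible metalation of ring B, LiTMP neither exchanges with C–Br nor acylates, and adding 5 to excess base keeps 6 away from unreacted ester; closest known reaction types are the anionic ortho-Fries rearrangement of O-aryl carbamates and the halogen–lithium-exchange-triggered acyl migration of o-halophenyl esters.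

Step 5
Reactants: 7 [3,5-bis(benzyloxy)phenyl](3-bromo-5-chloro-6-hydroxy-2-methoxy-4-methylphenyl)methanone
Product: 9 4,6-bis(benzyloxy)-2-(3-bromo-5-chloro-6-hydroxy-2-methoxy-4-methylbenzoyl)benzaldehyde, via aryl iminium chloride 8 (not isolated)
Conditions: POCl3 (3 equiv) premixed with DMF at 0 °C, then 7, 70 °C; then H2O, 50 °C
Reagents that add atoms: N,N-dimethylformamide, CN(C)C=O; water, O
Why: Vilsmeier–Haack formylation attacks ring B para to one benzyloxy group and ortho to the other (the two such positions are equivalent, and the carbon between the two ethers is hindered), as with 3,5-dialkoxybenzoates; ring A has no free position.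

Step 6
Reactants: 9 4,6-bis(benzyloxy)-2-(3-bromo-5-chloro-6-hydroxy-2-methoxy-4-methylbenzoyl)benzaldehyde
Product: 10 4,6-bis(benzyloxy)-2-(3-bromo-5-chloro-6-hydroxy-2-methoxy-4-methylbenzoyl)-3-iodobenzaldehyde
Conditions: NIS (1.1 equiv), CF3CO2H (0.3 equiv), MeCN, rt, dark
Reagents that add atoms: N-iodosuccinimide, O=C1CCC(=O)N1I
Why: Acid-activated electrophilic aromatic iodination goes to the remaining carbon that is para to one benzyloxy group and ortho to the other (the usual 5-position of a 2,4-dialkoxybenzaldehyde), which is the carbon that must carry the prenyl group.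

Step 7
Reactants: 10 4,6-bis(benzyloxy)-2-(3-bromo-5-chloro-6-hydroxy-2-methoxy-4-methylbenzoyl)-3-iodobenzaldehyde
Product: 11 2-(3-bromo-5-chloro-6-hydroxy-2-methoxy-4-methylbenzoyl)-4,6-dihydroxy-3-iodobenzaldehyde
Conditions: BCl3 (5 equiv), pentamethylbenzene (6 equiv), CH2Cl2, −78 °C to −40 °C; then H2O
Reagents that add atoms: none
Why: Lewis-acid debenzylation with a non-basic cation scavenger cleaves aryl benzyl ethers at low temperature without touching C–I, C–Br, C–Cl or the aldehyde, and the ring A methyl ether should survive below −40 °C because the boron is tied up in the phenoxide–ketone chelate.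

Step 8
Reactants: 11 2-(3-bromo-5-chloro-6-hydroxy-2-methoxy-4-methylbenzoyl)-4,6-dihydroxy-3-iodobenzaldehyde; 12 tributyl(3-methylbut-2-en-1-yl)stannane
Product: 13 Pestalone H [2-(3-bromo-5-chloro-6-hydroxy-2-methoxy-4-methylbenzoyl)-4,6-dihydroxy-3-(3-methylbut-2-en-1-yl)benzaldehyde]
Conditions: Pd2(dba)3 (5 mol%), AsPh3 (20 mol%), CuI (10 mol%), degassed DMF, 50 °C
Reagents that add atoms: none
Why: Stille coupling with zerovalent palladium inserts into the C–I bond far faster than into the di-ortho-substituted, electron-rich C–Br or C–Cl of ring A, the stannane transfers the prenyl group through its CH2 terminus, and the neutral conditions avoid the base-induced redox isomerisation of the o-aroylbenzaldehyde.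

## Compound list

1 | 3-methoxy-5-methylphenol | COc1cc(C)cc(O)c1 | starting material
2 | 2-chloro-5-methoxy-3-methylphenol | COc1cc(O)c(Cl)c(C)c1 | intermediate
3 | 4-bromo-2-chloro-5-methoxy-3-methylphenol | COc1cc(O)c(Cl)c(C)c1Br | intermediate
4 | 3,5-bis(benzyloxy)benzoic acid | OC(=O)c1cc(OCc2ccccc2)cc(OCc2ccccc2)c1 | starting material
5 | 4-bromo-2-chloro-5-methoxy-3-methylphenyl 3,5-bis(benzyloxy)benzoate | COc1cc(OC(=O)c2cc(OCc3ccccc3)cc(OCc3ccccc3)c2)c(Cl)c(C)c1Br | intermediate
6 | ortho-lithiated ester: [2-{[3,5-bis(benzyloxy)benzoyl]oxy}-5-bromo-3-chloro-6-methoxy-4-methylphenyl]lithium | COc1c(Br)c(C)c(Cl)c(OC(=O)c2cc(OCc3ccccc3)cc(OCc3ccccc3)c2)c1[Li] | intermediate (not isolated)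
7 | [3,5-bis(benzyloxy)phenyl](3-bromo-5-chloro-6-hydroxy-2-methoxy-4-methylphenyl)methanone | COc1c(Br)c(C)c(Cl)c(O)c1C(=O)c1cc(OCc2ccccc2)cc(OCc2ccccc2)c1 | intermediate
8 | aryl iminium chloride: N-{[2,4-bis(benzyloxy)-6-(3-bromo-5-chloro-6-hydroxy-2-methoxy-4-methylbenzoyl)phenyl]methylidene}-N-methylmethanaminium chloride | COc1c(Br)c(C)c(Cl)c(O)c1C(=O)c1cc(OCc2ccccc2)cc(OCc2ccccc2)c1C=[N+](C)C.[Cl-] | intermediate (not isolated)
9 | 4,6-bis(benzyloxy)-2-(3-bromo-5-chloro-6-hydroxy-2-methoxy-4-methylbenzoyl)benzaldehyde | COc1c(Br)c(C)c(Cl)c(O)c1C(=O)c1cc(OCc2ccccc2)cc(OCc2ccccc2)c1C=O | intermediate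
10 | 4,6-bis(benzyloxy)-2-(3-bromo-5-chloro-6-hydroxy-2-methoxy-4-methylbenzoyl)-3-iodobenzaldehyde | COc1c(Br)c(C)c(Cl)c(O)c1C(=O)c1c(I)c(OCc2ccccc2)cc(OCc2ccccc2)c1C=O | intermediate
11 | 2-(3-bromo-5-chloro-6-hydroxy-2-methoxy-4-methylbenzoyl)-4,6-dihydroxy-3-iodobenzaldehyde | COc1c(Br)c(C)c(Cl)c(O)c1C(=O)c1c(I)c(O)cc(O)c1C=O | intermediate
12 | tributyl(3-methylbut-2-en-1-yl)stannane | CCCC[Sn](CCCC)(CCCC)CC=C(C)C | starting material
13 | Pestalone H, 2-(3-bromo-5-chloro-6-hydroxy-2-methoxy-4-methylbenzoyl)-4,6-dihydroxy-3-(3-methylbut-2-en-1-yl)benzaldehyde | COc1c(Br)c(C)c(Cl)c(O)c1C(=O)c1c(C=O)c(O)cc(O)c1CC=C(C)C | target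

## Step count and risks

Total steps: 8. Longest linear sequence: 8 (1 to 13); acid 4 and stannane 12 are bought.

The three steps most likely to fail:

**Step 1 (site of the first halogen).** Chlorine may also enter para to the OH, giving an isomer that is hard to separate. The fallback reverses the order of halogenation and the directing principle. It sets out from 1: para-selective bromination with tetrabutylammonium tribromide in CH2Cl2/MeOH gives 4-bromo-3-methoxy-5-methylphenol F1. Its only unhindered activated carbon, between OH and CH3 and para to OMe, is then chlorinated with N-chlorosuccinimide in MeCN. The fallback comes back to the route at 3.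

**Step 4 (the proposed new ester Fries).** Competing metalation of ring B or intermolecular acylation could lower the yield. The fallback uses known chemistry and sets out from 3. The last ring A hydrogen is iodinated with NIS in MeCN to give 4-bromo-2-chloro-6-iodo-5-methoxy-3-methylphenol F2. F2 is esterified with 4 (DCC, DMAP) to give 4-bromo-2-chloro-6-iodo-5-methoxy-3-methylphenyl 3,5-bis(benzyloxy)benzoate F3. Treating F3 with n-BuLi in THF at −100 °C causes iodine–lithium exchange, which is much faster than bromine–lithium exchange or carbonyl addition. This generates the same aryllithium 6 by the established halogen–metal-exchange-triggered acyl migration. The fallback comes back to the route at 7.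

**Step 8 (prenyl transfer to a hindered iodide on a sensitive product).** The stannane may couple partly through its substituted terminus, giving the 1,1-dimethylallyl isomer, or transmetalate slowly. The fallback sets out from 11. Stille coupling with allyltributylstannane (same catalyst system) has no regiochemical ambiguity and transmetalates faster; it gives 2-(3-bromo-5-chloro-6-hydroxy-2-methoxy-4-methylbenzoyl)-4,6-dihydroxy-3-(prop-2-en-1-yl)benzaldehyde F4. Olefin cross-metathesis of F4 with 2-methylbut-2-ene, using the second-generation Grubbs catalyst RuCl2(=CHPh)(H2IMes)(PCy3) in CH2Cl2 at 40 °C, converts the allyl group into the prenyl group. The fallback comes back to the route at 13.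

## Further compounds

F1 | step 1 | 4-bromo-3-methoxy-5-methylphenol | COc1cc(O)cc(C)c1Br
F2 | step 4 | 4-bromo-2-chloro-6-iodo-5-methoxy-3-methylphenol | COc1c(I)c(O)c(Cl)c(C)c1Br
F3 | step 4 | 4-bromo-2-chloro-6-iodo-5-methoxy-3-methylphenyl 3,5-bis(benzyloxy)benzoate | COc1c(I)c(OC(=O)c2cc(OCc3ccccc3)cc(OCc3ccccc3)c2)c(Cl)c(C)c1Br
F4 | step 8 | 2-(3-bromo-5-chloro-6-hydroxy-2-methoxy-4-methylbenzoyl)-4,6-dihydroxy-3-(prop-2-en-1-yl)benzaldehyde | COc1c(Br)c(C)c(Cl)c(O)c1C(=O)c1c(CC=C)c(O)cc(O)c1C=O
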